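The molecule is cut at the bond between the acyclic quaternary carbon C3 of the side chain and its C2 methylene, the arm that leads to the ring. In one operation a lithiated secondary allylic carbamate captures a primary alkylboronic ester and a boron-to-carbon 1,2-shift makes the C3–C2 bond and sets C3, giving a tertiary allylic boronic ester whose boron later becomes vinyl. The step exploits the fact that C3 bears methyl, vinyl, the E-C4=C5 alkenyl arm and the C2–C1 ethylene tether to ring carbon C1 of the trimethyl-methylidenecyclohexane. The precursors are the (S)-carbinol diisopropylcarbamate of the acyclic triene half and the pinacol boronate of the ring ethyl arm.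

Key step: step 25

Remark: the drawn isomer has the ring substituents at C1 and C3 trans, (1S,3S), and the chain (3S,4E,6S,9E,13R); in step 1 the ligand antipode is the one that gives the (3S) ketone.

Step 1
Reactants: 1 2-methylcyclohex-2-en-1-one
Product: 3 (3S)-2,2,3-trimethylcyclohexan-1-one, via aluminium enolate 2 (not isolated)
Conditions: Me3Al, copper thiophene-2-carboxylate Cu(O2CC4H3S) (2 mol %), BINOL-derived bis(1-phenylethyl)amine phosphoramidite (4 mol %), Et2O, −30 °C; then MeLi, THF, DMPU, MeI, −30 °C to rt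
Reagents that add atoms: trimethylaluminium, C[Al](C)C; iodomethane, CI
Why: Copper-catalysed asymmetric conjugate addition sets C3 under ligand control, and the regiodefined enolate, activated as its lithium ate complex, is methylated at the substituted α-carbon (conjugate addition–enolate alkylation).

Step 2
Reactants: 3 (3S)-2,2,3-trimethylcyclohexan-1-one
Product: 4 (3S,6Z)-6-(hydroxymethylidene)-2,2,3-trimethylcyclohexan-1-one
Conditions: NaH, HCO2Et, EtOH (cat.), THF, 0 °C to rt; aq. HCl
Reagents that add atoms: ethyl formate, CCOC=O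
Why: Claisen-type formylation can occur only at C6, the sole enolisable α-carbon, and the product rests as the chelated enol.

Step 3
Reactants: 4 (3S,6Z)-6-(hydroxymethylidene)-2,2,3-trimethylcyclohexan-1-one
Product: 5 (3S,6E)-2,2,3-trimethyl-6-[(propan-2-yloxy)methylidene]cyclohexan-1-one
Conditions: 2-iodopropane, K2CO3, acetone, reflux
Reagents that add atoms: 2-iodopropane, CC(C)I
Why: O-alkylation of the β-keto aldehyde enolate with a secondary iodide should give the vinylogous ester (isopropoxymethylene derivative).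

Step 4
Reactants: 5 (3S,6E)-2,2,3-trimethyl-6-[(propan-2-yloxy)methylidene]cyclohexan-1-one
Product: 7 (4S)-3,3,4-trimethylcyclohex-1-ene-1-carbaldehyde, via carbinol 6 (not isolated)
Conditions: LiAlH4, Et2O, 0 °C; then aq. HCl, THF, rt
Reagents that add atoms: water, O
Why: Hydride 1,2-reduction of the vinylogous ester, then acid-induced allylic ionisation and enol ether hydrolysis, is the classical reductive 1,3-carbonyl transposition; the C4 stereocentre is not touched.

Step 5
Reactants: 7 (4S)-3,3,4-trimethylcyclohex-1-ene-1-carbaldehyde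
Product: 8 [(4S)-3,3,4-trimethylcyclohex-1-en-1-yl]methanol
Conditions: NaBH4, CeCl3·7H2O, MeOH, 0 °C
Reagents that add atoms: none
Why: Luche reduction gives the primary allylic alcohol by clean 1,2-addition.

Step 6
Reactants: 8 [(4S)-3,3,4-trimethylcyclohex-1-en-1-yl]methanol
Product: 10 ethyl 2-[(1S,3S)-2,2,3-trimethyl-6-methylidenecyclohexyl]acetate, via ketene acetal 9 (not isolated)
Conditions: MeC(OEt)3, EtCO2H (cat.), 140 °C, distilling EtOH
Reagents that add atoms: triethyl orthoacetate, CCOC(C)(OCC)OCC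
Why: The Johnson–Claisen rearrangement forms the ring C–CH2 bond and the exocyclic methylene in one [3,3] shift, and the new stereocentre should arise by axial bond formation at C2 of 8 anti to the pseudoaxial C3 methyl in the half-chair with equatorial C4 methyl, which places the new arm trans to that methyl.

Step 7
Reactants: 10 ethyl 2-[(1S,3S)-2,2,3-trimethyl-6-methylidenecyclohexyl]acetate
Product: 11 2-[(1S,3S)-2,2,3-trimethyl-6-methylidenecyclohexyl]ethan-1-ol
Conditions: LiAlH4, Et2O, 0 °C
Reagents that add atoms: none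
Why: Hydride reduction of the ester leaves the isolated 1,1-disubstituted alkene alone.

Step 8
Reactants: 11 2-[(1S,3S)-2,2,3-trimethyl-6-methylidenecyclohexyl]ethan-1-ol
Product: 12 (1S,3S)-1-(2-iodoethyl)-2,2,3-trimethyl-6-methylidenecyclohexane
Conditions: I2, PPh3, imidazole, CH2Cl2, 0 °C to rt
Reagents that add atoms: iodine, [I][I]
Why: Appel-type iodination of the primary alcohol proceeds without a cation that could move the exocyclic alkene.

Step 9
Reactants: 12 (1S,3S)-1-(2-iodoethyl)-2,2,3-trimethyl-6-methylidenecyclohexane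
Product: 13 4,4,5,5-tetramethyl-2-{2-[(1S,3S)-2,2,3-trimethyl-6-methylidenecyclohexyl]ethyl}-1,3,2-dioxaborolane
Conditions: B2pin2, CuI (10 mol %), PPh3 (13 mol %), LiOMe, DMF, rt
Reagents that add atoms: bis(pinacolato)diboron, CC1(C)OB(OC1(C)C)B1OC(C)(C)C(C)(C)O1
Why: Copper-catalysed borylation of a primary alkyl iodide gives the pinacol boronate, and the pentenyl-type radical that may intervene has no fast cyclisation channel.

Step 10
Reactants: 14 methyl (2R)-3-hydroxy-2-methylpropanoate
Product: 15 methyl (2R)-3-{[tert-butyl(dimethyl)silyl]oxy}-2-methylpropanoate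
Conditions: t-BuMe2SiCl, imidazole, CH2Cl2, rt
Reagents that add atoms: tert-butyl(chloro)dimethylsilane, CC(C)(C)[Si](C)(C)Cl
Why: Silylation of the primary alcohol is a standard protection that does not affect the α-stereocentre.

Step 11
Reactants: 15 methyl (2R)-3-{[tert-butyl(dimethyl)silyl]oxy}-2-methylpropanoate
Product: 16 (2R)-3-{[tert-butyl(dimethyl)silyl]oxy}-2-methylpropanal
Conditions: i-Bu2AlH, CH2Cl2, −78 °C
Reagents that add atoms: none
Why: Partial ester reduction at low temperature stops at the aldehyde through the stable tetrahedral aluminate.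

Step 12
Reactants: 16 (2R)-3-{[tert-butyl(dimethyl)silyl]oxy}-2-methylpropanal
Product: 17 tert-butyl(dimethyl){[(2S)-2-methylbut-3-en-1-yl]oxy}silane
Conditions: Ph3PCH3Br, KN(SiMe3)2, THF, −78 to 0 °C
Reagents that add atoms: methyltriphenylphosphonium bromide, C[P+](c1ccccc1)(c1ccccc1)c1ccccc1.[Br-]
Why: Salt-free Wittig methylenation at low temperature converts the aldehyde into the vinyl group fast enough to preserve the α-stereocentre.

Step 13
Reactants: 18 (4S)-1-methyl-4-(prop-1-en-2-yl)cyclohex-1-ene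
Product: 19 (4S)-1-methyl-4-(prop-1-en-2-yl)-7-oxabicyclo[4.1.0]heptane
Conditions: m-CPBA, NaHCO3, CH2Cl2, 0 °C
Reagents that add atoms: 3-chloroperoxybenzoic acid, OOC(=O)c1cccc(Cl)c1
Why: Prilezhaev epoxidation prefers the electron-richer trisubstituted ring alkene over the isopropenyl group, and both epoxide epimers converge in step 14.

Step 14
Reactants: 19 (4S)-1-methyl-4-(prop-1-en-2-yl)-7-oxabicyclo[4.1.0]heptane
Product: 20 (3S)-6-oxo-3-(prop-1-en-2-yl)heptanal
Conditions: H5IO6, THF/H2O, 0 °C to rt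
Reagents that add atoms: water, O
Why: Periodic acid opens the epoxide and cleaves the glycol (Malaprade cleavage) to the keto aldehyde without touching the allylic stereocentre.

Step 15
Reactants: 20 (3S)-6-oxo-3-(prop-1-en-2-yl)heptanal
Product: 21 (3S)-6-oxo-3-(prop-1-en-2-yl)heptanoic acid
Conditions: NaClO2, NaH2PO4, 2-methylbut-2-ene, t-BuOH/H2O, rt
Reagents that add atoms: sodium chlorite, [Na+].[O-]Cl=O
Why: Pinnick oxidation is selective for the aldehyde, and the scavenger alkene shields the isopropenyl group from hypochlorous acid.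

Step 16
Reactants: 21 (3S)-6-oxo-3-(prop-1-en-2-yl)heptanoic acid
Product: 23 (5R)-5,6-dimethylhept-6-en-2-one, via thiohydroxamate ester 22 (not isolated)
Conditions: N-hydroxypyridine-2-thione, DCC, DMAP (cat.), CH2Cl2, 0 °C to rt, dark; then t-BuSH, tungsten lamp, rt
Reagents that add atoms: none
Why: Barton reductive decarboxylation turns the former ring CH2 into the C5 methyl, and hydrogen transfer from the thiol should outrun the slow 3-exo closure of the homoallylic radical; the stereocentre is not involved.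

Step 17
Reactants: 23 (5R)-5,6-dimethylhept-6-en-2-one
Product: 25 (5R)-5,6-dimethylhept-6-en-1-yne, via enol phosphate 24 (not isolated)
Conditions: i-Pr2NLi, THF, −78 °C; ClP(O)(OEt)2, −78 °C to rt; then i-Pr2NLi (2.3 equiv), −78 °C to rt
Reagents that add atoms: none
Why: Kinetic enolisation toward the methyl group, O-phosphorylation and base-induced elimination of the terminal enol phosphate give the alkyne, which is held as its acetylide until work-up.

Step 18
Reactants: 25 (5R)-5,6-dimethylhept-6-en-1-yne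
Product: 27 (1E,5R)-1-iodo-2,5,6-trimethylhepta-1,6-diene, via alkenylalane 26 (not isolated)
Conditions: Me3Al, Cp2ZrCl2 (0.25 equiv), CH2Cl2, 0 °C to rt; then I2, THF, −30 °C
Reagents that add atoms: trimethylaluminium, C[Al](C)C; iodine, [I][I]
Why: Zirconium-catalysed syn-carboalumination (Negishi) places methyl on the internal alkyne carbon and iodinolysis with retention fixes the E geometry; the 1,1-disubstituted alkene is inert to this reagent.

Step 19
Reactants: 17 tert-butyl(dimethyl){[(2S)-2-methylbut-3-en-1-yl]oxy}silane; 27 (1E,5R)-1-iodo-2,5,6-trimethylhepta-1,6-diene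
Product: 29 tert-butyl(dimethyl){[(2S,5E,9R)-2,6,9,10-tetramethylundeca-5,10-dien-1-yl]oxy}silane, via alkylborane 28 (not isolated)
Conditions: 9-BBN dimer, THF, rt; then 27, Pd(dppf)Cl2 (5 mol %), AsPh3, Cs2CO3, DMF/H2O, rt
Reagents that add atoms: none
Why: Anti-Markovnikov hydroboration of the monosubstituted alkene and B-alkyl Suzuki–Miyaura coupling with retention of the iodoalkene geometry join the two chiral-pool pieces and give the E-trisubstituted alkene.

Step 20
Reactants: 29 tert-butyl(dimethyl){[(2S,5E,9R)-2,6,9,10-tetramethylundeca-5,10-dien-1-yl]oxy}silane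
Product: 30 (2S,5E,9R)-2,6,9,10-tetramethylundeca-5,10-dien-1-ol
Conditions: Bu4NF, THF, 0 °C to rt
Reagents that add atoms: none
Why: Fluoride-mediated desilylation frees the primary alcohol.

Step 21
Reactants: 30 (2S,5E,9R)-2,6,9,10-tetramethylundeca-5,10-dien-1-ol
Product: 31 (2S,5E,9R)-2,6,9,10-tetramethylundeca-5,10-dienal
Conditions: Dess–Martin periodinane, NaHCO3, CH2Cl2, 0 °C to rt
Reagents that add atoms: none
Why: Buffered Dess–Martin oxidation should give the α-methyl aldehyde without epimerisation, and it is used at once.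

Step 22
Reactants: 31 (2S,5E,9R)-2,6,9,10-tetramethylundeca-5,10-dienal
Product: 32 (3E,5S,8E,12R)-5,9,12,13-tetramethyltetradeca-3,8,13-trien-2-one
Conditions: Ph3P=CHC(O)CH3, CH2Cl2, 40 °C
Reagents that add atoms: 1-(triphenyl-λ5-phosphanylidene)propan-2-one, CC(=O)C=P(c1ccccc1)(c1ccccc1)c1ccccc1
Why: The Wittig reaction with the stabilised acetonyl ylide is E-selective and neutral, so the α-stereocentre should survive.

Step 23
Reactants: 32 (3E,5S,8E,12R)-5,9,12,13-tetramethyltetradeca-3,8,13-trien-2-one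
Product: 33 (2S,3E,5S,8E,12R)-5,9,12,13-tetramethyltetradeca-3,8,13-trien-2-ol
Conditions: (R)-2-methyl-CBS-oxazaborolidine (0.2 equiv), catecholborane, toluene, −78 °C
Reagents that add atoms: none
Why: In the Corey–Bakshi–Shibata reduction the alkenyl group acts as the large substituent, so the (R)-catalyst should give the (2S) carbinol under catalyst control, and catecholborane does not hydroborate the remote alkenes.

Step 24
Reactants: 33 (2S,3E,5S,8E,12R)-5,9,12,13-tetramethyltetradeca-3,8,13-trien-2-ol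
Product: 34 (2S,3E,5S,8E,12R)-5,9,12,13-tetramethyltetradeca-3,8,13-trien-2-yl N,N-di(propan-2-yl)carbamate
Conditions: NaH, THF, 0 °C; i-Pr2NCOCl, reflux
Reagents that add atoms: N,N-di(propan-2-yl)carbamoyl chloride, CC(C)N(C(C)C)C(Cl)=O
Why: O-carbamoylation of the alkoxide installs the directing and leaving group with retention at the carbinol carbon.

Step 25
Reactants: 34 (2S,3E,5S,8E,12R)-5,9,12,13-tetramethyltetradeca-3,8,13-trien-2-yl N,N-di(propan-2-yl)carbamate; 13 4,4,5,5-tetramethyl-2-{2-[(1S,3S)-2,2,3-trimethyl-6-methylidenecyclohexyl]ethyl}-1,3,2-dioxaborolane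
Product: 37 4,4,5,5-tetramethyl-2-[(3S,4E,6S,9E,13R)-3,6,10,13,14-pentamethyl-1-[(1S,3S)-2,2,3-trimethyl-6-methylidenecyclohexyl]pentadeca-4,9,14-trien-3-yl]-1,3,2-dioxaborolane, via lithiated carbamate 35 (not isolated), via boronate complex 36 (not isolated)
Conditions: s-BuLi (1.2 equiv), TMEDA, Et2O, −78 °C; then 13 in Et2O, −78 °C; then MgBr2·OEt2, MeOH, −78 °C to rt
Reagents that add atoms: none
Why: s-BuLi/TMEDA removes the carbinol hydrogen with retention, the carbamoyl oxygen holding lithium at the α-carbon of the configurationally stable allyl species 35, which adds to boron of 13 with retention to give 36. On warming, the primary alkyl group shifts from boron to carbon antiperiplanar to the departing carbamate, with inversion, and forms the C3–C2 bond; this is the lithiation–borylation of enantioenriched secondary allylic carbamates, a stereospecific 1,2-metallate rearrangement. No ring closes. The new quaternary stereocentre C3 is controlled only by the carbinol configuration from step 23, which the retention–retention–inversion sequence transfers independently of the remote stereocentres. The step needs α- over γ-borylation and migration faster than reversal of 36. The first is secured by the carbamate-chelated lithium at the α-carbon, the second by the unhindered primary migrating group, the good carbamate leaving group and the magnesium bromide/methanol promoter.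

Step 26
Reactants: 37 4,4,5,5-tetramethyl-2-[(3S,4E,6S,9E,13R)-3,6,10,13,14-pentamethyl-1-[(1S,3S)-2,2,3-trimethyl-6-methylidenecyclohexyl]pentadeca-4,9,14-trien-3-yl]-1,3,2-dioxaborolane
Product: 40 (1S,3S)-1-[(3S,4E,6S,9E,13R)-3-ethenyl-3,6,10,13,14-pentamethylpentadeca-4,9,14-trien-1-yl]-2,2,3-trimethyl-6-methylidenecyclohexane, via vinylboronate complex 38 (not isolated), via iodoalkyl boronate 39 (not isolated)
Conditions: vinyllithium (from tetravinylstannane and MeLi), THF, −78 °C; I2, MeOH, −78 °C; NaOMe, MeOH, −78 °C to rt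
Reagents that add atoms: vinyllithium, [Li]C=C
Why: In the Zweifel olefination iodine triggers the 1,2-shift of the tertiary allylic group from boron to the vinyl carbon with retention, and methoxide-induced anti elimination of boron and iodide leaves the vinyl group on the quaternary carbon.

Compound list
1 | 2-methylcyclohex-2-en-1-one | CC1=CCCCC1=O | starting material
2 | dimethylaluminium (3S)-2,3-dimethylcyclohex-1-en-1-olate | C[Al](C)OC1=C(C)[C@@H](C)CCC1 | intermediate
3 | (3S)-2,2,3-trimethylcyclohexan-1-one | O=C1CCC[C@H](C)C1(C)C | intermediate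
4 | (3S,6Z)-6-(hydroxymethylidene)-2,2,3-trimethylcyclohexan-1-one | O=C1/C(=C\O)CC[C@H](C)C1(C)C | intermediate
5 | (3S,6E)-2,2,3-trimethyl-6-[(propan-2-yloxy)methylidene]cyclohexan-1-one | O=C1/C(=C/OC(C)C)CC[C@H](C)C1(C)C | intermediate
6 | (3S,6E)-2,2,3-trimethyl-6-[(propan-2-yloxy)methylidene]cyclohexan-1-ol (both carbinol epimers) | OC1/C(=C/OC(C)C)CC[C@H](C)C1(C)C | intermediate
7 | (4S)-3,3,4-trimethylcyclohex-1-ene-1-carbaldehyde | O=CC1=CC(C)(C)[C@@H](C)CC1 | intermediate
8 | [(4S)-3,3,4-trimethylcyclohex-1-en-1-yl]methanol | OCC1=CC(C)(C)[C@@H](C)CC1 | intermediate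
9 | (4S)-1-{[(1-ethoxyethenyl)oxy]methyl}-3,3,4-trimethylcyclohex-1-ene | C=C(OCC)OCC1=CC(C)(C)[C@@H](C)CC1 | intermediate
10 | ethyl 2-[(1S,3S)-2,2,3-trimethyl-6-methylidenecyclohexyl]acetate | CCOC(=O)C[C@H]1C(=C)CC[C@H](C)C1(C)C | intermediate
11 | 2-[(1S,3S)-2,2,3-trimethyl-6-methylidenecyclohexyl]ethan-1-ol | OCC[C@H]1C(=C)CC[C@H](C)C1(C)C | intermediate
12 | (1S,3S)-1-(2-iodoethyl)-2,2,3-trimethyl-6-methylidenecyclohexane | ICC[C@H]1C(=C)CC[C@H](C)C1(C)C | intermediate
13 | 4,4,5,5-tetramethyl-2-{2-[(1S,3S)-2,2,3-trimethyl-6-methylidenecyclohexyl]ethyl}-1,3,2-dioxaborolane | CC1(C)OB(CC[C@H]2C(=C)CC[C@H](C)C2(C)C)OC1(C)C | intermediate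
14 | methyl (2R)-3-hydroxy-2-methylpropanoate | COC(=O)[C@H](C)CO | starting material
15 | methyl (2R)-3-{[tert-butyl(dimethyl)silyl]oxy}-2-methylpropanoate | COC(=O)[C@H](C)CO[Si](C)(C)C(C)(C)C | intermediate
16 | (2R)-3-{[tert-butyl(dimethyl)silyl]oxy}-2-methylpropanal | O=C[C@H](C)CO[Si](C)(C)C(C)(C)C | intermediate
17 | tert-butyl(dimethyl){[(2S)-2-methylbut-3-en-1-yl]oxy}silane | C=C[C@H](C)CO[Si](C)(C)C(C)(C)C | intermediate
18 | (4S)-1-methyl-4-(prop-1-en-2-yl)cyclohex-1-ene, (S)-limonene | CC1=CC[C@H](CC1)C(C)=C | starting material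
19 | (4S)-1-methyl-4-(prop-1-en-2-yl)-7-oxabicyclo[4.1.0]heptane (both epoxide epimers) | CC12OC1C[C@H](CC2)C(C)=C | intermediate
20 | (3S)-6-oxo-3-(prop-1-en-2-yl)heptanal | O=CC[C@H](CCC(C)=O)C(C)=C | intermediate
21 | (3S)-6-oxo-3-(prop-1-en-2-yl)heptanoic acid | OC(=O)C[C@H](CCC(C)=O)C(C)=C | intermediate
22 | 2-sulfanylidenepyridin-1(2H)-yl (3S)-6-oxo-3-(prop-1-en-2-yl)heptanoate | S=C1C=CC=CN1OC(=O)C[C@H](CCC(C)=O)C(C)=C | intermediate
23 | (5R)-5,6-dimethylhept-6-en-2-one | CC(=O)CC[C@@H](C)C(C)=C | intermediate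
24 | diethyl (5R)-5,6-dimethylhepta-1,6-dien-2-yl phosphate | C=C(CC[C@@H](C)C(C)=C)OP(=O)(OCC)OCC | intermediate
25 | (5R)-5,6-dimethylhept-6-en-1-yne | C#CCC[C@@H](C)C(C)=C | intermediate
26 | dimethyl[(1E,5R)-2,5,6-trimethylhepta-1,6-dien-1-yl]alumane | C[Al](C)/C=C(\C)CC[C@@H](C)C(C)=C | intermediate
27 | (1E,5R)-1-iodo-2,5,6-trimethylhepta-1,6-diene | I/C=C(\C)CC[C@@H](C)C(C)=C | intermediate
28 | 9-[(3S)-4-{[tert-butyl(dimethyl)silyl]oxy}-3-methylbutyl]-9-borabicyclo[3.3.1]nonane | B1(CC[C@H](C)CO[Si](C)(C)C(C)(C)C)C2CCCC1CCC2 | intermediate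
29 | tert-butyl(dimethyl){[(2S,5E,9R)-2,6,9,10-tetramethylundeca-5,10-dien-1-yl]oxy}silane | CC(C)(C)[Si](C)(C)OC[C@@H](C)CC/C=C(\C)CC[C@@H](C)C(C)=C | intermediate
30 | (2S,5E,9R)-2,6,9,10-tetramethylundeca-5,10-dien-1-ol | OC[C@@H](C)CC/C=C(\C)CC[C@@H](C)C(C)=C | intermediate
31 | (2S,5E,9R)-2,6,9,10-tetramethylundeca-5,10-dienal | O=C[C@@H](C)CC/C=C(\C)CC[C@@H](C)C(C)=C | intermediate
32 | (3E,5S,8E,12R)-5,9,12,13-tetramethyltetradeca-3,8,13-trien-2-one | CC(=O)/C=C/[C@@H](C)CC/C=C(\C)CC[C@@H](C)C(C)=C | intermediate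
33 | (2S,3E,5S,8E,12R)-5,9,12,13-tetramethyltetradeca-3,8,13-trien-2-ol | C[C@H](O)/C=C/[C@@H](C)CC/C=C(\C)CC[C@@H](C)C(C)=C | intermediate
34 | (2S,3E,5S,8E,12R)-5,9,12,13-tetramethyltetradeca-3,8,13-trien-2-yl N,N-di(propan-2-yl)carbamate | C[C@H](OC(=O)N(C(C)C)C(C)C)/C=C/[C@@H](C)CC/C=C(\C)CC[C@@H](C)C(=C)C | intermediate
35 | α-lithiated carbamate of 34 (lithium at C2, configuration retained) | C[C@]([Li])(OC(=O)N(C(C)C)C(C)C)/C=C/[C@@H](C)CC/C=C(\C)CC[C@@H](C)C(=C)C | intermediate
36 | lithium boronate complex of 35 and 13 | [Li+].C[C@]([B-]1(CC[C@H]2C(=C)CC[C@H](C)C2(C)C)OC(C)(C)C(C)(C)O1)(OC(=O)N(C(C)C)C(C)C)/C=C/[C@@H](C)CC/C=C(\C)CC[C@@H](C)C(=C)C | intermediate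
37 | 4,4,5,5-tetramethyl-2-[(3S,4E,6S,9E,13R)-3,6,10,13,14-pentamethyl-1-[(1S,3S)-2,2,3-trimethyl-6-methylidenecyclohexyl]pentadeca-4,9,14-trien-3-yl]-1,3,2-dioxaborolane | CC1(C)OB(OC1(C)C)[C@@](C)(/C=C/[C@@H](C)CC/C=C(\C)CC[C@@H](C)C(=C)C)CC[C@H]2C(=C)CC[C@H](C)C2(C)C | intermediate
38 | lithium vinylboronate complex of 37 | [Li+].C=C[B-]1(OC(C)(C)C(C)(C)O1)[C@@](C)(/C=C/[C@@H](C)CC/C=C(\C)CC[C@@H](C)C(=C)C)CC[C@H]2C(=C)CC[C@H](C)C2(C)C | intermediate
39 | β-iodoalkyl pinacol boronate formed by the 1,2-shift (both epimers at the boron-bearing carbon) | ICC(B1OC(C)(C)C(C)(C)O1)[C@@](C)(/C=C/[C@@H](C)CC/C=C(\C)CC[C@@H](C)C(=C)C)CC[C@H]2C(=C)CC[C@H](C)C2(C)C | intermediate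
40 | (1S,3S)-1-[(3S,4E,6S,9E,13R)-3-ethenyl-3,6,10,13,14-pentamethylpentadeca-4,9,14-trien-1-yl]-2,2,3-trimethyl-6-methylidenecyclohexane | C=C[C@@](C)(/C=C/[C@@H](C)CC/C=C(\C)CC[C@@H](C)C(=C)C)CC[C@H]1C(=C)CC[C@H](C)C1(C)C | target

Total step count: 26. Longest linear sequence: 14 steps (18 to 40, steps 13 to 26).

Steps most likely to fail

Step 25. The hindered pinacol boronate complex may revert to the lithiated carbamate faster than it rearranges, so that the carbenoid loses its configuration or is protonated. The fallback changes the boron partner. Iodide 12 is borylated with bis(neopentyl glycolato)diboron (CuI, PPh3, LiOMe, DMF) to the neopentyl glycol boronate F1. Its less shielded boron should take up the lithium carbenoid from 34 more firmly and rearrange more readily, giving the tertiary neopentyl glycol boronate F2. F2 is vinylated by the same Zweifel protocol and the route is rejoined at 40.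

Step 6. The sigmatropic shift may deliver carbon to the wrong face of the ring alkene (poor or reversed facial selectivity), which would give the cis ring isomer.

Step 23. Incomplete facial discrimination in hydride delivery to the enone would give the carbinol epimer, which the key step would carry into the quaternary centre. The fallback takes the carbinol from the chiral pool. Alcohol 30 is converted by Mitsunobu reaction with 1-phenyl-1H-tetrazole-5-thiol into the sulfide F3, which is oxidised with (NH4)6Mo7O24/H2O2 to the sulfone F4. Julia–Kocienski olefination of F4 (KN(SiMe3)2, DME, −60 °C) with (2S)-2-{[tert-butyl(dimethyl)silyl]oxy}propanal, made from ethyl (S)-lactate, gives the E-allylic silyl ether F5. Desilylation with Bu4NF rejoins the route at 33.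

Further compounds
F1 | step 25 | 5,5-dimethyl-2-{2-[(1S,3S)-2,2,3-trimethyl-6-methylidenecyclohexyl]ethyl}-1,3,2-dioxaborinane | CC1(C)COB(CC[C@H]2C(=C)CC[C@H](C)C2(C)C)OC1
F2 | step 25 | 5,5-dimethyl-2-[(3S,4E,6S,9E,13R)-3,6,10,13,14-pentamethyl-1-[(1S,3S)-2,2,3-trimethyl-6-methylidenecyclohexyl]pentadeca-4,9,14-trien-3-yl]-1,3,2-dioxaborinane | CC1(C)COB(OC1)[C@@](C)(/C=C/[C@@H](C)CC/C=C(\C)CC[C@@H](C)C(=C)C)CC[C@H]2C(=C)CC[C@H](C)C2(C)C
F3 | step 23 | 1-phenyl-5-{[(2S,5E,9R)-2,6,9,10-tetramethylundeca-5,10-dien-1-yl]sulfanyl}-1H-tetrazole | c1ccccc1-n1nnnc1SC[C@@H](C)CC/C=C(\C)CC[C@@H](C)C(C)=C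
F4 | step 23 | 1-phenyl-5-{[(2S,5E,9R)-2,6,9,10-tetramethylundeca-5,10-dien-1-yl]sulfonyl}-1H-tetrazole | c1ccccc1-n1nnnc1S(=O)(=O)C[C@@H](C)CC/C=C(\C)CC[C@@H](C)C(C)=C
F5 | step 23 | tert-butyl(dimethyl){[(2S,3E,5S,8E,12R)-5,9,12,13-tetramethyltetradeca-3,8,13-trien-2-yl]oxy}silane | C[C@H](O[Si](C)(C)C(C)(C)C)/C=C/[C@@H](C)CC/C=C(\C)CC[C@@H](C)C(C)=C
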